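(The numbers in the tables were generated by integration for an exercise, and the scatter is random.)

The leftover that matters in this flask is the unused nucleophile, charged at 1.05 equiv.

- maple: electrophile 0.50 M; nucleophile 1.05 equiv; the very flask that is asked about, followed so far
- flask: electrophile 0.50 M; nucleophile 1.05 equiv; time 15 min

maple run (percent of the electrophile charged)

| time / s | electrophile / % | target / % |
|---|---|---|
| 10.0 | 94.6 | 0.4 |
| 20.0 | 88.1 | 2.2 |
| 30.0 | 82.1 | 2.8 |
| 50.0 | 73.7 | 4.6 |
| 80.0 | 64.0 | 4.7 |

(scatter of a reading: 1 percentage point)

- part of the electrophile that has reacted at 15 min
- share of the unused nucleophile that is free and not bound as protonated nucleophile, at 15 min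

- what has gone from electrophile into another species counts as reacted, even if it can come back
- the earlier runs do not show how much of nucleophile is bound; that part of a forecast is a guess

The bench rule for a nearly equimolar pair is one nucleophile per electrophile lost, with a second-order fall. My own reckoning starts there. The last maple reading gives a second-order constant k = 0.0141 /M/s, so c, the part of the electrophile reacted, is reckoned at 86.4% at 15 min, and one-for-one counting leaves 18.6% of the electrophile charge as nucleophile.

That counting stops at a ratio. At 80.0 s the maple run has lost 36.0% of its electrophile but shows 4.7% target. The target share s, target formed per electrophile reacted (a selectivity), reads 0.131, with a scatter of 1 percentage point on the target reading.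

Freeze s, and suppose each target frees one acid that binds one further nucleophile. With charge N and target T, both per electrophile charged, the free share fr of the unused nucleophile is (N − 2T)/(N − T). At T = s·c = 11.3%, this reckoning gives fr = 88.0% for the flask.

The forecast says c = 71% and fr = 15%, on the ground that “free nucleophile runs nearly out”. My reckoning stands higher on c and on fr.

The flask gives c = 82.5% and fr = 77.9%.

    nucleophile + acid set free ⇌ protonated nucleophile, settled at all times (K = 70.0 /M)
    electrophile + nucleophile → acid set free + target (k = 0.0956 /M/min)
    2 electrophile → self-condensation product (k = 0.215 /M/min)
    electrophile ⇌ dormant form (K = 0.807, k = 0.138 /min)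

At 15 min this flask holds 19.7% target, a share of 0.239 of the electrophile reacted by then, nearly twice the s of 0.131 read at 80.0 s. Take the neighbour flask with 0.20 M electrophile and the same equivalents, where c = 69.9%. There the frozen s reckons T = 9.13% and a free share of 90.5%. That flask holds 12.1% target, and its fr is 88.0%.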